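Build this flask one process at a time, and carry through it the pool of target, counted with its product in the second phase.

substrate 2.0 mM; reagent in the second phase 3.60 mM; time 1.5 min; volume of the second phase over the first 0.50

1. the state of affairs at 1.5 min: stopped, and by what, or still going (it is still moving / forward and back rates have come level / all of the substrate has reacted)
2. share of the substrate used up at 1.5 min
3. target at 1.5 min, in percent of the substrate charged

- target is meant together with its product in the second phase
- in the second phase: reagent in the second phase, product in the second phase; everything else is in the first
- charges count per volume of the first phase; a concentration in a rate is the amount of a species over the volume of its own phase; every rate counts per litre of the first phase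
- what has gone from substrate into another species counts as reacted, even if it can come back
- the reaction counts as stopped when no species that holds the substrate changes by six tenths of a point or more over the second half of the time
- run time (flask): 1.5 min

    reagent in the reaction phase ⇌ reagent in the second phase, rate k1*([reagent in the reaction phase] - [reagent in the second phase]/K1) per volume of the first phase (K1 = 0.823, k1 = 0.0171 s⁻¹)
    substrate + reagent in the reaction phase → target (k2 = 40.2 M⁻¹ s⁻¹)
    target ⇌ product in the second phase, rate k3*([target] - [product in the second phase]/K3) per volume of the first phase (K3 = 0.699, k3 = 1.04 s⁻¹)
    target → decomposed product (k4 = 0.0296 s⁻¹)
    substrate ⇌ dormant form (K5 = 6.3, k5 = 0.0517 s⁻¹)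
    reagent in the reaction phase → decomposed reagent (k6 = 0.0806 s⁻¹)

With the main step alone, the reagent charge of 3.60 mM exceeds the 2.0 mM of substrate, so substrate is the limiting reagent and the ceiling for target is 100%.

Now add decay of the reagent in the reaction phase. Its constant 0.0806 s⁻¹ stands against 0.0804 s⁻¹ for step 2 at charged substrate, which gives substrate a share φ₀ = 49.9%, so at the start about half of the arriving reagent reaches substrate.

Next add the dormant form. Its relaxation half-life 0.193 min is short against the 1.5 min, and free substrate then falls towards the fraction 1/(1+K5) of what remains, which lowers the share to φ₁ = 12.0%. As my own rough guess I take the geometric mean of φ₀ and φ₁, so the pool made is 44.1% of the substrate charged.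

Last add decay of target. Transfer at 1.04 s⁻¹ is faster than decay at 0.0296 s⁻¹, so the two phases stay near partition and decay acts on the reaction-phase part. This gives kP = 0.0219 s⁻¹, the pool decay constant, step 4's constant divided by 1+K3·V1, and so a pool half-life of 0.528 min. Taking the pool as made at about the relaxation time τ = 16.7 s, a part 20.0% survives.

| Process added | My target at the asked time |
|---|---|
| Main step | 100% |
| Reagent decay | 89.8% |
| Dormant form | 44.1% |
| Target decay | 8.83% |

Even at my reckoned end level the pool falls by about 8.7 percentage points over a span as long as half the time, so I call the flask still moving.

The forecast says it is still moving, with conversion 91.6% (90.5% to 92.5%) and target 7.9% (7% to 8.8%), noting that “Target and its second-phase product equilibrate fast”. My figure for target is higher than its figure.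

In the simulation it is still moving, with conversion 91.5% and target 7.82%.

Target plus decomposed product in the flask at the asked time comes to 32.8%, less than my 44.1%. Read the same flask at 6.0 min, and kP, reckoned with nothing new made, takes 7.82% down to 0.0210%. Reagent in the second phase still stood at 4.82% of its charge at the asked time, and that neighbour flask reads 0.0301%.

(The numbers were drawn at random within sensible limits; no experiment stands behind them.)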